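**Strategy.** The route rests on cutting ring B at two adjacent positions, the C1–C1' biaryl bond and the C2–O bond. A 3-benzyloxyaryne, unmasked from an ortho-iodoaryl 4-chlorobenzenesulfonate, accepts the ring C aryl Grignard reagent at C1; the arylmagnesium left at C2 is borylated and oxidised, so the biaryl bond and the second catechol oxygen of ring B arise in one flask. The step exploits the contiguous C1 aryl, C2 hydroxyl, C3 hydroxyl array of ring B and the C5 ethylene arm lying meta to C1 and C3, which lets a symmetrical 5-substituted resorcinol, iodinated at C2 and differentiated as benzyl ether and sulfonate, serve as precursor.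

Key step: step 10

Remark on the chemistry: ring B is the 2,3-dihydroxyphenyl ring (C1 carries ring C, C5 the arm) and ring C is the 4',5'-dihydroxyphenyl ring (C2' carries its arm). The Wittig product 4 is taken on as an E/Z mixture because its alkene is saturated in the next step, so its SMILES carries no alkene descriptor. The Horner–Wadsworth–Emmons product 13 is drawn as the E isomer expected from that reaction; any Z isomer would be reduced to the same compound 14. The target has no stereocentre, and its biaryl axis, with only two ortho substituents, is assumed to rotate freely.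

**Step 1**
Reactants: 1 3,5-bis(benzyloxy)benzaldehyde; 2 (3-methoxybenzyl)triphenylphosphonium chloride
Product: 4 1,3-bis(benzyloxy)-5-[2-(3-methoxyphenyl)ethenyl]benzene (E/Z mixture), via phosphonium ylide 3 (not isolated)
Conditions: KOt-Bu, THF, 0 °C → 25 °C
Reagents that add atoms: none
Why: Wittig olefination of a non-enolisable aryl aldehyde with a semi-stabilised benzylic ylide is reliable, and starting from the bis-benzyl ether avoids olefinating a free bis-phenol.

**Step 2**
Reactants: 4 1,3-bis(benzyloxy)-5-[2-(3-methoxyphenyl)ethenyl]benzene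
Product: 5 5-[2-(3-methoxyphenyl)ethyl]benzene-1,3-diol
Conditions: H2 (1 atm), 10% Pd/C, EtOAc/MeOH, 25 °C
Reagents that add atoms: none
Why: Catalytic hydrogenation saturates the stilbene and hydrogenolyses both aryl benzyl ethers in the same operation while the aryl methyl ether is inert, so the symmetrical resorcinol is unveiled without a separate deprotection.

**Step 3**
Reactants: 5 5-[2-(3-methoxyphenyl)ethyl]benzene-1,3-diol
Product: 6 2-iodo-5-[2-(3-methoxyphenyl)ethyl]benzene-1,3-diol
Conditions: I2 (1.05 equiv), NaHCO3, THF/H2O, 0 °C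
Reagents that add atoms: iodine, II
Why: Electrophilic aromatic iodination of the resorcinol monoanion in aqueous bicarbonate should take place at C2, ortho to both oxygens, since C4 and C6 are additionally shielded by the C5 side chain and the anisole ring is far less nucleophilic.

**Step 4**
Reactants: 6 2-iodo-5-[2-(3-methoxyphenyl)ethyl]benzene-1,3-diol
Product: 7 3-(benzyloxy)-2-iodo-5-[2-(3-methoxyphenyl)ethyl]phenol
Conditions: BnBr (1.0 equiv), K2CO3 (1.1 equiv), acetone, reflux
Reagents that add atoms: benzyl bromide, BrCc1ccccc1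
Why: Williamson etherification with one equivalent of benzyl bromide converts one of the two equivalent phenols; the bis-ether is separable and unreacted 6 can be recycled.

**Step 5**
Reactants: 7 3-(benzyloxy)-2-iodo-5-[2-(3-methoxyphenyl)ethyl]phenol
Product: 8 3-(benzyloxy)-2-iodo-5-[2-(3-methoxyphenyl)ethyl]phenyl 4-chlorobenzenesulfonate
Conditions: 4-ClC6H4SO2Cl, Et3N, DMAP (cat.), CH2Cl2, 0 °C → 25 °C
Reagents that add atoms: 4-chlorobenzenesulfonyl chloride, O=S(=O)(Cl)c1ccc(Cl)cc1
Why: O-Sulfonylation of a phenol under amine base is routine, and the 4-chlorobenzenesulfonate is chosen because it tolerates iodine–magnesium exchange at low temperature yet departs on warming, whereas a triflate is prone to attack at sulfur.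

**Step 6**
Reactants: 9 3,4-bis(benzyloxy)benzaldehyde
Product: 10 4,5-bis(benzyloxy)-2-bromobenzaldehyde
Conditions: Br2 (1.1 equiv), NaOAc, AcOH, 25 °C
Reagents that add atoms: bromine, BrBr
Why: Electrophilic aromatic bromination should go para to the C3 benzyloxy group (the more donating oxygen, since the C4 oxygen is conjugated with the formyl group), and the acetate buffer protects the benzyl ethers from HBr.

**Step 7**
Reactants: 10 4,5-bis(benzyloxy)-2-bromobenzaldehyde; 11 diethyl (3-methoxybenzyl)phosphonate
Product: 13 (E)-1,2-bis(benzyloxy)-4-bromo-5-[2-(3-methoxyphenyl)ethenyl]benzene, via potassium phosphonate carbanion 12 (not isolated)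
Conditions: KOt-Bu, THF, 0 °C → 25 °C
Reagents that add atoms: none
Why: Horner–Wadsworth–Emmons olefination of the non-enolisable aryl aldehyde with the benzylic phosphonate carbanion should give the E stilbene, the geometry that diimide reduces most readily, while the aryl bromide is inert to the carbanion and the phosphate by-product is removed by aqueous extraction.

**Step 8**
Reactants: 13 (E)-1,2-bis(benzyloxy)-4-bromo-5-[2-(3-methoxyphenyl)ethenyl]benzene
Product: 14 1,2-bis(benzyloxy)-4-bromo-5-[2-(3-methoxyphenyl)ethyl]benzene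
Conditions: TsNHNH2 (excess), NaOAc, DME/H2O, reflux
Reagents that add atoms: none
Why: Diimide reduction, with diimide generated by fragmentation of the sulfonohydrazide, delivers two hydrogens to the C=C bond in a concerted manner and spares the aryl bromide and the benzyl ethers, which hydrogenation over palladium would endanger.

**Step 9**
Reactants: 14 1,2-bis(benzyloxy)-4-bromo-5-[2-(3-methoxyphenyl)ethyl]benzene
Product: 15 {4,5-bis(benzyloxy)-2-[2-(3-methoxyphenyl)ethyl]phenyl}magnesium bromide
Conditions: Mg turnings, LiCl, i-Bu2AlH (1 mol%), THF, 25 °C; titrated solution used directly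
Reagents that add atoms: magnesium, [Mg]
Why: Direct insertion of magnesium into the aryl C–Br bond, accelerated by LiCl, is standard Grignard formation, and aryl benzyl and methyl ethers are compatible with it.

**Step 10**
Reactants: 8 3-(benzyloxy)-2-iodo-5-[2-(3-methoxyphenyl)ethyl]phenyl 4-chlorobenzenesulfonate; 15 {4,5-bis(benzyloxy)-2-[2-(3-methoxyphenyl)ethyl]phenyl}magnesium bromide
Product: 20 3,4',5'-tris(benzyloxy)-2',5-bis[2-(3-methoxyphenyl)ethyl]-[1,1'-biphenyl]-2-ol, via magnesiated sulfonate 16 (not isolated), via 3-benzyloxyaryne 17 (not isolated), via biarylmagnesium bromide 18 (not isolated), via dimethyl arylboronate 19 (not isolated)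
Conditions: i-PrMgCl (1.05 equiv), THF, −78 °C, 30 min; then 15 (1.5 equiv), −78 → 25 °C; B(OMe)3 (5 equiv), 0 → 25 °C; 30% aq H2O2, 0 → 25 °C
Reagents that add atoms: hydrogen peroxide, OO (the C2 oxygen of 20); isopropylmagnesium chloride, CC(C)[Mg]Cl (Mg and Cl of 16 only); trimethyl borate, COB(OC)OC (boron and methoxy groups of 19 only)
Why: Iodine–magnesium exchange on 8 at −78 °C gives arylmagnesium 16, which on warming loses 4-chlorobenzenesulfonate by beta-elimination to give aryne 17; Grignard reagent 15 adds across the strained triple bond to give 18, which is borylated to 19 and oxidised by peroxide with aryl migration from boron to oxygen. The closest known reaction type is carbomagnesiation of 3-alkoxyarynes generated from 2-iodoaryl sulfonates with electrophilic capture of the new arylmagnesium, joined to the standard borate/peroxide hydroxylation of aryl Grignard reagents. No ring is closed and no stereocentre is formed. The step needs regioselective addition: the inductively withdrawing C3 benzyloxy group distorts the aryne so that C1 is the more electrophilic carbon and stabilises the developing carbanion at C2, so the aryl group should enter at C1 and magnesium should remain at C2. Chemoselectivity rests on completing the exchange at −78 °C before 15 is added, so that no i-PrMgCl remains to add to the aryne, and on keeping 15 in excess so that 18 does not compete for 17.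

**Step 11**
Reactants: 20 3,4',5'-tris(benzyloxy)-2',5-bis[2-(3-methoxyphenyl)ethyl]-[1,1'-biphenyl]-2-ol
Product: 21 isoplagilin
Conditions: H2 (1 atm), 10% Pd/C, EtOAc/MeOH, 25 °C; filtration and concentration under argon
Reagents that add atoms: none
Why: Hydrogenolysis of the three aryl benzyl ethers over palladium on carbon leaves the methyl ethers, the biaryl and the bibenzyl units untouched; air is excluded because the product is a bis-catechol.

**Compound list**

1 | 3,5-bis(benzyloxy)benzaldehyde | O=Cc1cc(OCc2ccccc2)cc(OCc2ccccc2)c1 | starting material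
2 | (3-methoxybenzyl)triphenylphosphonium chloride | COc1cccc(C[P+](c2ccccc2)(c2ccccc2)c2ccccc2)c1.[Cl-] | starting material
3 | (3-methoxybenzylidene)triphenylphosphorane (ylide; not isolated) | COc1cccc(C=P(c2ccccc2)(c2ccccc2)c2ccccc2)c1 | intermediate
4 | 1,3-bis(benzyloxy)-5-[2-(3-methoxyphenyl)ethenyl]benzene (E/Z mixture) | COc1cccc(C=Cc2cc(OCc3ccccc3)cc(OCc3ccccc3)c2)c1 | intermediate
5 | 5-[2-(3-methoxyphenyl)ethyl]benzene-1,3-diol | COc1cccc(CCc2cc(O)cc(O)c2)c1 | intermediate
6 | 2-iodo-5-[2-(3-methoxyphenyl)ethyl]benzene-1,3-diol | COc1cccc(CCc2cc(O)c(I)c(O)c2)c1 | intermediate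
7 | 3-(benzyloxy)-2-iodo-5-[2-(3-methoxyphenyl)ethyl]phenol | COc1cccc(CCc2cc(O)c(I)c(OCc3ccccc3)c2)c1 | intermediate
8 | 3-(benzyloxy)-2-iodo-5-[2-(3-methoxyphenyl)ethyl]phenyl 4-chlorobenzenesulfonate | COc1cccc(CCc2cc(OCc3ccccc3)c(I)c(OS(=O)(=O)c3ccc(Cl)cc3)c2)c1 | intermediate
9 | 3,4-bis(benzyloxy)benzaldehyde | O=Cc1ccc(OCc2ccccc2)c(OCc2ccccc2)c1 | starting material
10 | 4,5-bis(benzyloxy)-2-bromobenzaldehyde | O=Cc1cc(OCc2ccccc2)c(OCc2ccccc2)cc1Br | intermediate
11 | diethyl (3-methoxybenzyl)phosphonate | COc1cccc(CP(=O)(OCC)OCC)c1 | starting material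
12 | potassium salt of the diethyl (3-methoxybenzyl)phosphonate carbanion (not isolated) | COc1cccc([CH-]P(=O)(OCC)OCC)c1.[K+] | intermediate
13 | (E)-1,2-bis(benzyloxy)-4-bromo-5-[2-(3-methoxyphenyl)ethenyl]benzene | COc1cccc(/C=C/c2cc(OCc3ccccc3)c(OCc3ccccc3)cc2Br)c1 | intermediate
14 | 1,2-bis(benzyloxy)-4-bromo-5-[2-(3-methoxyphenyl)ethyl]benzene | COc1cccc(CCc2cc(OCc3ccccc3)c(OCc3ccccc3)cc2Br)c1 | intermediate
15 | {4,5-bis(benzyloxy)-2-[2-(3-methoxyphenyl)ethyl]phenyl}magnesium bromide (THF solution) | COc1cccc(CCc2cc(OCc3ccccc3)c(OCc3ccccc3)cc2[Mg]Br)c1 | intermediate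
16 | {2-(benzyloxy)-6-[(4-chlorobenzenesulfonyl)oxy]-4-[2-(3-methoxyphenyl)ethyl]phenyl}magnesium chloride (not isolated) | COc1cccc(CCc2cc(OCc3ccccc3)c([Mg]Cl)c(OS(=O)(=O)c3ccc(Cl)cc3)c2)c1 | intermediate
17 | 3-(benzyloxy)-5-[2-(3-methoxyphenyl)ethyl]-1,2-didehydrobenzene (aryne; not isolated) | COc1cccc(CCC2=CC#CC(OCc3ccccc3)=C2)c1 | intermediate
18 | {3,4',5'-tris(benzyloxy)-2',5-bis[2-(3-methoxyphenyl)ethyl]-[1,1'-biphenyl]-2-yl}magnesium bromide (not isolated) | COc1cccc(CCc2cc(OCc3ccccc3)c([Mg]Br)c(-c3cc(OCc4ccccc4)c(OCc4ccccc4)cc3CCc3cccc(OC)c3)c2)c1 | intermediate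
19 | dimethyl {3,4',5'-tris(benzyloxy)-2',5-bis[2-(3-methoxyphenyl)ethyl]-[1,1'-biphenyl]-2-yl}boronate (not isolated) | COc1cccc(CCc2cc(OCc3ccccc3)c(B(OC)OC)c(-c3cc(OCc4ccccc4)c(OCc4ccccc4)cc3CCc3cccc(OC)c3)c2)c1 | intermediate
20 | 3,4',5'-tris(benzyloxy)-2',5-bis[2-(3-methoxyphenyl)ethyl]-[1,1'-biphenyl]-2-ol | COc1cccc(CCc2cc(OCc3ccccc3)c(O)c(-c3cc(OCc4ccccc4)c(OCc4ccccc4)cc3CCc3cccc(OC)c3)c2)c1 | intermediate
21 | isoplagilin, 2',5-bis[2-(3-methoxyphenyl)ethyl]-[1,1'-biphenyl]-2,3,4',5'-tetrol | COc1cccc(CCc2cc(O)c(O)c(-c3cc(O)c(O)cc3CCc3cccc(OC)c3)c2)c1 | target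

**Totals**

Total step count: 11 (steps 1–5 for the ring B sulfonate, steps 6–9 for the ring C Grignard reagent, steps 10 and 11 after convergence).
Longest linear sequence: 7 steps (1, 2, 3, 4, 5, 10, 11).

**Steps most likely to fail**

Step 10. The arylmagnesium at C2 of 18 is flanked by the C3 benzyloxy group and by the ortho-substituted ring C, so borylation may be slow and protonation on work-up would then leave hydrogen at C2. In addition, 18 may add to a second aryne if 15 runs short. The fallback separates carbon–carbon from carbon–oxygen bond formation. It sets out from 8 and 15, which are taken to 18 exactly as in step 10. The borate is replaced by iodine, a small and fast electrophile, which should give 3,4',5'-tris(benzyloxy)-2-iodo-2',5-bis[2-(3-methoxyphenyl)ethyl]-1,1'-biphenyl F1. After isolation, F1 is hydroxylated by palladium-catalysed coupling with hydroxide (Pd2(dba)3, t-BuXPhos, KOH, 1,4-dioxane/H2O, 100 °C), which comes back to the route at 20.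

Step 3. Iodination may lack positional control, with attack at C4 or C6 or a second iodination. The fallback fixes the position by directed ortho-metalation and sets out from 5. Protection with MOMCl and i-Pr2NEt in CH2Cl2 should give 1-[2-(3-methoxyphenyl)ethyl]-3,5-bis(methoxymethoxy)benzene F2. n-BuLi in THF at 0 °C should deprotonate the doubly activated position between the two acetal oxygens to give {4-[2-(3-methoxyphenyl)ethyl]-2,6-bis(methoxymethoxy)phenyl}lithium F3. Quenching with I2 should give 2-iodo-5-[2-(3-methoxyphenyl)ethyl]-1,3-bis(methoxymethoxy)benzene F4. Mild acid (HCl in MeOH, 25 °C) then removes both acetals and comes back to the route at 6.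

Step 4. The two hydroxyls of 6 are equivalent, so over-alkylation to the bis-ether and incomplete conversion can erode the supply of 7. The fallback reverses the order of differentiation and sets out from 6. One equivalent of 4-chlorobenzenesulfonyl chloride (Et3N, CH2Cl2, −20 °C, slow addition) should give 3-hydroxy-2-iodo-5-[2-(3-methoxyphenyl)ethyl]phenyl 4-chlorobenzenesulfonate F5. The first sulfonate is electron-withdrawing and lowers the nucleophilicity of the remaining phenol toward a second sulfonylation. Benzylation of F5 (BnBr, K2CO3, acetone, reflux) then comes back to the route at 8, bypassing 7.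

**Further compounds**

F1 | step 10 | 3,4',5'-tris(benzyloxy)-2-iodo-2',5-bis[2-(3-methoxyphenyl)ethyl]-1,1'-biphenyl | COc1cccc(CCc2cc(OCc3ccccc3)c(I)c(-c3cc(OCc4ccccc4)c(OCc4ccccc4)cc3CCc3cccc(OC)c3)c2)c1
F2 | step 3 | 1-[2-(3-methoxyphenyl)ethyl]-3,5-bis(methoxymethoxy)benzene | COCOc1cc(CCc2cccc(OC)c2)cc(OCOC)c1
F3 | step 3 | {4-[2-(3-methoxyphenyl)ethyl]-2,6-bis(methoxymethoxy)phenyl}lithium | COCOc1cc(CCc2cccc(OC)c2)cc(OCOC)c1[Li]
F4 | step 3 | 2-iodo-5-[2-(3-methoxyphenyl)ethyl]-1,3-bis(methoxymethoxy)benzene | COCOc1cc(CCc2cccc(OC)c2)cc(OCOC)c1I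
F5 | step 4 | 3-hydroxy-2-iodo-5-[2-(3-methoxyphenyl)ethyl]phenyl 4-chlorobenzenesulfonate | COc1cccc(CCc2cc(O)c(I)c(OS(=O)(=O)c3ccc(Cl)cc3)c2)c1
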